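The route rests on cutting the bond between C8 of the flavonol A ring and the benzylic/allylic stereocentre. Because C8 lies ortho to the C7 phenol oxygen and the stereocentre carries a vinyl group, the array O7–C7–C8–CH(Ar)–CH=C is the retron of an aromatic Claisen rearrangement. The precursor is therefore a 7-O-ether of 3,5-di-O-acetylgalangin with an enantioenriched (R,E)-4-arylbut-3-en-2-yl group (guaiacyl unit as acetate), in which the two halves are joined only through oxygen. One thermal [3,3] shift forges C8–C, transposes the allyl unit and relays the carbinol configuration to the diarylmethine carbon; ethenolysis then trims the relay methyl.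

Key step: step 6

Remark on the chemistry: with the CIP ranks flavon-8-yl > guaiacyl > vinyl > H the target stereocentre is (R); dehydrozingerone and galangin are taken as the commercial starting materials.

Step 1
Reactants: 1 dehydrozingerone [(E)-4-(4-hydroxy-3-methoxyphenyl)but-3-en-2-one]
Product: 2 (E)-4-(4-acetoxy-3-methoxyphenyl)but-3-en-2-one
Conditions: Ac2O, pyridine, DMAP (cat.), CH2Cl2, 0 °C to rt
Reagents that add atoms: acetic anhydride CC(=O)OC(C)=O
Why: Phenol O-acetylation (acyl transfer) masks the guaiacyl OH for the Mitsunobu step and makes the aryl ring non-donating, which should disfavour later ionisation of the allylic C–O bond.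

Step 2
Reactants: 2 (E)-4-(4-acetoxy-3-methoxyphenyl)but-3-en-2-one
Product: 3 (S,E)-4-(4-acetoxy-3-methoxyphenyl)but-3-en-2-ol
Conditions: (R)-Me-CBS (10 mol %), catecholborane, toluene, −78 °C; pH 7 buffer work-up
Reagents that add atoms: none
Why: Corey–Bakshi–Shibata reduction, in which the (R)-oxazaborolidine treats the styryl group as the large substituent and delivers hydride 1,2 to give the (S)-carbinol, while catecholborane at low temperature should spare the alkene and the aryl acetate.

Step 3
Reactants: 4 galangin (3,5,7-trihydroxyflavone)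
Product: 5 3,5,7-tri-O-acetylgalangin
Conditions: Ac2O, pyridine, DMAP (cat.), rt
Reagents that add atoms: acetic anhydride CC(=O)OC(C)=O
Why: Exhaustive O-acetylation (acyl transfer), with DMAP ensuring that the chelated 5-OH also reacts.

Step 4
Reactants: 5 3,5,7-tri-O-acetylgalangin
Product: 6 3,5-di-O-acetylgalangin (free 7-OH)
Conditions: PhSH, imidazole (cat.), NMP, 0 °C
Reagents that add atoms: none
Why: Regioselective thiolysis of an aryl acetate, a known way to free the 7-OH of peracetylated flavones and flavonols, because the 7-phenoxide (para to the C4 carbonyl) is the best leaving group.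

Step 5
Reactants: 6 3,5-di-O-acetylgalangin (free 7-OH); 3 (S,E)-4-(4-acetoxy-3-methoxyphenyl)but-3-en-2-ol
Product: 7 (R,E)-3,5-diacetoxy-7-{[4-(4-acetoxy-3-methoxyphenyl)but-3-en-2-yl]oxy}flavone
Conditions: PPh3, DIAD, THF, 0 °C to rt
Reagents that add atoms: none
Why: Mitsunobu etherification, in which the acidic 7-OH displaces the oxyphosphonium-activated secondary allylic alcohol by SN2 with inversion, turning the (S)-carbinol into the (R)-ether.

Step 6
Reactants: 7 (R,E)-3,5-diacetoxy-7-{[4-(4-acetoxy-3-methoxyphenyl)but-3-en-2-yl]oxy}flavone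
Product: 9 3,5-di-O-acetyl-8-[(1R,2E)-1-(4-acetoxy-3-methoxyphenyl)but-2-en-1-yl]galangin (free 7-OH), via C8-dearomatised ortho-dienone 8 (not isolated)
Conditions: mesitylene, 180 °C (sealed tube), Ar
Reagents that add atoms: none
Why: On heating, ether 7 should undergo a concerted, suprafacial [3,3]-sigmatropic shift in which the O7–C bond breaks as C8 bonds to the aryl-bearing alkene terminus, giving the ortho-dienone 8, which enolises to the C7 phenol 9. The closest known reaction type is the thermal aromatic Claisen rearrangement of aryl cinnamyl ethers (well used on 7-allyloxy-chromones and -flavones), run here with 1,3-chirality transfer from a secondary allylic aryl ether. No ring of the product is closed; the six-membered array O7–C7–C8···C–C–C exists only in the chair transition state. The new stereocentre is controlled by the carbinol centre of 7: with the methyl group pseudo-equatorial and the (E)-aryl group equatorial, the (R)-C–O configuration is relayed to the (R)-C8–C configuration and the new double bond is (E). The step needs C8 over C6 selectivity and a concerted rather than ionic course: the 5-acetate removes the 5-OH···O=C4 chelate so that the bond fixation of the benzopyranone (higher C7–C8 π-bond order) should direct the shift to C8, the para position (C4a) is a ring-fusion carbon so no para-shift can follow, and the non-polar medium together with the non-donating acetoxyaryl group disfavours heterolysis to an allyl cation.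

Step 7
Reactants: 9 3,5-di-O-acetyl-8-[(1R,2E)-1-(4-acetoxy-3-methoxyphenyl)but-2-en-1-yl]galangin (free 7-OH)
Product: 10 3,5-di-O-acetyl-8-[(1R)-1-(4-acetoxy-3-methoxyphenyl)prop-2-en-1-yl]galangin (free 7-OH)
Conditions: Hoveyda–Grubbs II (10 mol %), ethylene (5 bar), 1,4-benzoquinone (cat.), toluene, 50 °C
Reagents that add atoms: ethylene C=C
Why: Ethenolysis (olefin cross-metathesis with ethylene) exchanges the propenyl terminus for CH2 with loss of propene, does not touch the stereocentre, converges any minor (Z)-isomer, and benzoquinone should suppress Ru–H double-bond migration.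

Step 8
Reactants: 10 3,5-di-O-acetyl-8-[(1R)-1-(4-acetoxy-3-methoxyphenyl)prop-2-en-1-yl]galangin (free 7-OH)
Product: 11 8-[(1R)-1-(4-hydroxy-3-methoxyphenyl)prop-2-en-1-yl]-3,5,7-trihydroxyflavone (target)
Conditions: NH3 (7 M in MeOH), 0 °C to rt, Ar; evaporate, dilute AcOH wash
Reagents that add atoms: none
Why: Ammonolysis of the three aryl/enol acetates (acyl transfer) should free the 3-, 5- and guaiacyl hydroxyls under conditions too mild to epimerise the diarylmethine carbon or move the vinyl double bond.

Compound list
1 | dehydrozingerone, (E)-4-(4-hydroxy-3-methoxyphenyl)but-3-en-2-one | CC(=O)/C=C/c1ccc(O)c(OC)c1 | starting material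
2 | (E)-4-(4-acetoxy-3-methoxyphenyl)but-3-en-2-one | CC(=O)/C=C/c1ccc(OC(C)=O)c(OC)c1 | intermediate
3 | (S,E)-4-(4-acetoxy-3-methoxyphenyl)but-3-en-2-ol | C[C@H](O)/C=C/c1ccc(OC(C)=O)c(OC)c1 | intermediate
4 | galangin (3,5,7-trihydroxyflavone) | O=c1c(O)c(-c2ccccc2)oc2cc(O)cc(O)c12 | starting material
5 | 3,5,7-tri-O-acetylgalangin | CC(=O)Oc1cc(OC(C)=O)c2c(=O)c(OC(C)=O)c(-c3ccccc3)oc2c1 | intermediate
6 | 3,5-di-O-acetylgalangin (free 7-OH) | Oc1cc(OC(C)=O)c2c(=O)c(OC(C)=O)c(-c3ccccc3)oc2c1 | intermediate
7 | (R,E)-3,5-diacetoxy-7-{[4-(4-acetoxy-3-methoxyphenyl)but-3-en-2-yl]oxy}flavone | C[C@@H](Oc1cc(OC(C)=O)c2c(=O)c(OC(C)=O)c(-c3ccccc3)oc2c1)/C=C/c1ccc(OC(C)=O)c(OC)c1 | intermediate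
8 | C8-dearomatised ortho-dienone, 3,5-diacetoxy-8-[(E)-1-(4-acetoxy-3-methoxyphenyl)but-2-en-1-yl]-2-phenyl-8H-chromene-4,7-dione; C8 is sp3 and (S), side-chain carbon arranged in space as in 9; formed in the flask, not isolated | C/C=C/[C@H](c1ccc(OC(C)=O)c(OC)c1)[C@@H]1C(=O)C=C(OC(C)=O)C2=C1OC(c1ccccc1)=C(OC(C)=O)C2=O | intermediate
9 | 3,5-di-O-acetyl-8-[(1R,2E)-1-(4-acetoxy-3-methoxyphenyl)but-2-en-1-yl]galangin (free 7-OH) | C/C=C/[C@H](c1ccc(OC(C)=O)c(OC)c1)c1c(O)cc(OC(C)=O)c2c(=O)c(OC(C)=O)c(-c3ccccc3)oc12 | intermediate
10 | 3,5-di-O-acetyl-8-[(1R)-1-(4-acetoxy-3-methoxyphenyl)prop-2-en-1-yl]galangin (free 7-OH) | C=C[C@H](c1ccc(OC(C)=O)c(OC)c1)c1c(O)cc(OC(C)=O)c2c(=O)c(OC(C)=O)c(-c3ccccc3)oc12 | intermediate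
11 | 8-[(1R)-1-(4-hydroxy-3-methoxyphenyl)prop-2-en-1-yl]-3,5,7-trihydroxyflavone | C=C[C@H](c1ccc(O)c(OC)c1)c1c(O)cc(O)c2c(=O)c(O)c(-c3ccccc3)oc12 | target

Total step count: 8. Longest linear sequence: 6 steps (steps 3, 4, 5, 6, 7, 8 from galangin; equally steps 1, 2, 5, 6, 7, 8 from dehydrozingerone).

Steps most likely to fail

Step 6. The relay of configuration may leak: the secondary, doubly activated allylic C–O bond may partly break heterolytically and return as an ion pair, or part of the material may react through the chair with the methyl group axial. Some of the shift may also go to C6. The fallback sets out from 6 and comes back to the route at 10; it gives up chirality transfer in favour of a primary ether, which is much less prone to ionisation, and a separation of enantiomers. Commercial coniferyl alcohol would be acetylated at the phenol only (Ac2O, aq. NaOH, 0 °C) to give 4-O-acetylconiferyl alcohol F1. Mitsunobu coupling of F1 with 6 (PPh3, DIAD, THF) would give the achiral 7-O-cinnamyl ether F2. Heating F2 (mesitylene, 180 °C) would lead through the racemic ortho-dienone F3 to racemic 3,5-di-O-acetyl-8-[1-(4-acetoxy-3-methoxyphenyl)prop-2-enyl]galangin F4, with no relay methyl and therefore no ethenolysis. Preparative chromatography on a chiral stationary phase would then separate 10 from the unwanted (S)-enantiomer F5, and 10 goes on to step 8.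

Step 5. The oxyphosphonium intermediate of a secondary cinnamyl-type alcohol may react in part by SN1 or SN2′ pathways, which would erode the configuration or give the transposed ether, or it may eliminate to the diene. The fallback sets out from 2 and comes back at 7; it replaces SN2 inversion by a Pd π-allyl substitution with net retention. Reduction of 2 with (S)-Me-CBS and catecholborane would give the (R,E)-allylic alcohol F6, and methyl chloroformate with pyridine would convert it into the (R,E)-methyl carbonate F7. Tsuji–Trost etherification of F7 with phenol 6 (Pd(PPh3)4 cat., THF, rt) should proceed by ionisation with inversion followed by attack of the phenoxide anti to palladium at the methyl-bearing terminus, which keeps the styrene conjugation. The double inversion should deliver the (R)-ether 7.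

Step 7. Turnover at the internal alkene next to the bulky diarylmethine carbon may be slow, and ruthenium hydrides may move the double bond into conjugation with the aryl groups, destroying the stereocentre. The fallback sets out from 9 and comes back at 10; it turns the intermolecular ethenolysis into a ring closure through a temporary silicon tether on the neighbouring 7-OH. Silylation of 9 with chloro(dimethyl)vinylsilane and imidazole (CH2Cl2, used crude) would give the 7-O-(dimethylvinylsilyl) ether F8. Ring-closing metathesis (Hoveyda–Grubbs II or a Schrock molybdenum alkylidene, toluene, 60 °C) would expel propene and give the seven-membered cyclic alkenylsiloxane F9. Fluoride-promoted protodesilylation (TBAF, AcOH, THF) would then cleave the Si–O and Si–C bonds to give 10; any partly deacetylated material converges in step 8.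

Further compounds
F1 | step 6 | 4-O-acetylconiferyl alcohol, (E)-3-(4-acetoxy-3-methoxyphenyl)prop-2-en-1-ol | CC(=O)Oc1ccc(/C=C/CO)cc1OC
F2 | step 6 | (E)-3,5-diacetoxy-7-{[3-(4-acetoxy-3-methoxyphenyl)prop-2-en-1-yl]oxy}flavone | CC(=O)Oc1ccc(/C=C/COc2cc(OC(C)=O)c3c(=O)c(OC(C)=O)c(-c4ccccc4)oc3c2)cc1OC
F3 | step 6 | racemic ortho-dienone, 3,5-diacetoxy-8-[1-(4-acetoxy-3-methoxyphenyl)prop-2-en-1-yl]-2-phenyl-8H-chromene-4,7-dione (not isolated) | C=CC(c1ccc(OC(C)=O)c(OC)c1)C1C(=O)C=C(OC(C)=O)C2=C1OC(c1ccccc1)=C(OC(C)=O)C2=O
F4 | step 6 | racemic 3,5-di-O-acetyl-8-[1-(4-acetoxy-3-methoxyphenyl)prop-2-enyl]galangin | C=CC(c1ccc(OC(C)=O)c(OC)c1)c1c(O)cc(OC(C)=O)c2c(=O)c(OC(C)=O)c(-c3ccccc3)oc12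
F5 | step 6 | (S)-enantiomer of 10, 3,5-di-O-acetyl-8-[(1S)-1-(4-acetoxy-3-methoxyphenyl)prop-2-en-1-yl]galangin | C=C[C@@H](c1ccc(OC(C)=O)c(OC)c1)c1c(O)cc(OC(C)=O)c2c(=O)c(OC(C)=O)c(-c3ccccc3)oc12
F6 | step 5 | (R,E)-4-(4-acetoxy-3-methoxyphenyl)but-3-en-2-ol | C[C@@H](O)/C=C/c1ccc(OC(C)=O)c(OC)c1
F7 | step 5 | (R,E)-4-(4-acetoxy-3-methoxyphenyl)but-3-en-2-yl methyl carbonate | C[C@@H](OC(=O)OC)/C=C/c1ccc(OC(C)=O)c(OC)c1
F8 | step 7 | 7-O-(dimethylvinylsilyl) ether of 9 | C/C=C/[C@H](c1ccc(OC(C)=O)c(OC)c1)c1c(O[Si](C)(C)C=C)cc(OC(C)=O)c2c(=O)c(OC(C)=O)c(-c3ccccc3)oc12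
F9 | step 7 | cyclic alkenylsiloxane, seven-membered ring C7–O–SiMe2–CH=CH–CH(aryl)–C8 fused to the 3,5-diacetoxyflavone, (R) at the diarylmethine carbon | C[Si]1(C)C=C[C@H](c2ccc(OC(C)=O)c(OC)c2)c2c(O1)cc(OC(C)=O)c3c(=O)c(OC(C)=O)c(-c4ccccc4)oc23
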